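**Strategy.** The cyclohexene ring (C1 bearing OAc, C2=C3 with the CH2OBz arm on C3, C4–OH, C5–OBz, C6–OH) is cut at C3–C4 and C6–C1 into two three-carbon halves. The key step exploits that C4–C5–C6, three contiguous oxygenated ring carbons, are a dihydroxyacetone unit: with C5 as a ketone, both flanking carbons are nucleophilic. An amine-catalysed Michael/aldol [3+3] annulation of 1,3-bis(silyloxy)acetone with 4-(benzoyloxy)but-2-ynal (C1–C2–C3 plus the arm) forms both bonds and the C1, C4 and C6 stereocentres in one operation, while the labile C4 centre and the enal geometry converge. Hydride delivery from C1–O then reduces C5 and leaves the acetate on C1.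

Key step: step 3

Ring carbons keep the numbering C1–C6 defined above throughout the text.

Assumption: the D-configured threonine catalyst is taken to give the (6S,1R) sense, by analogy with its acyclic syn-aldol reactions of ketone 4; if the opposite sense is found, the L-configured catalyst is used.

**Step 1**
Reactants: 1 but-2-yne-1,4-diol
Product: 2 4-hydroxybut-2-yn-1-yl benzoate
Conditions: BzCl (0.3 equiv), pyridine, CH2Cl2/THF, 0 °C, diol in excess
Reagents that add atoms: benzoyl chloride, O=C(Cl)c1ccccc1
Why: acylation of a symmetric diol used in excess (pyridine-mediated esterification) should favour the monoester, and no stereocentre is involved.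

**Step 2**
Reactants: 2 4-hydroxybut-2-yn-1-yl benzoate
Product: 3 4-oxobut-2-yn-1-yl benzoate
Conditions: activated MnO2 (10 equiv), CH2Cl2, rt
Reagents that add atoms: none
Why: MnO2 oxidation of a propargylic alcohol should stop at the ynal and leave the benzoate untouched.

**Step 3**
Reactants: 3 4-oxobut-2-yn-1-yl benzoate; 4 1,3-bis(tert-butyldimethylsilyloxy)propan-2-one
Product: 6 (2S,5R,6S)-3-(benzoyloxymethyl)-2,6-bis(tert-butyldimethylsilyloxy)-5-hydroxycyclohex-3-en-1-one, via open-chain keto-enal 5 (not isolated)
Conditions: 4 (2 equiv), O-tert-butyl-D-threonine (30 mol%), 5-methyl-1H-tetrazole (10 mol%), NMP, 4 °C, 3 added over 12 h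
Reagents that add atoms: none
Why: Proposed new method: the primary-amine enamine of 4 should add through C4 to the β-carbon (C3) of ynal 3, an addition that is irreversible whereas the competing 1,2-aldol adduct can revert, and the resulting keto-enal 5 should then be closed by the enamine on the other α-carbon (C6) attacking the aldehyde (C1) in a 6-(enolexo)-exo-trig aldol. The closest known reaction types are amine-catalysed Michael/aldol [3+3] annulations of ketones with α,β-unsaturated aldehydes and the threonine-catalysed aldol reactions of ketone 4 itself. Only the Z enal can reach C6, and the E/Z isomers as well as both C4 epimers of 5 interconvert through the dienol of the doubly activated C4–H, so the mixture should be funnelled through one ring-closing transition state (dynamic kinetic resolution). In that half-chair the C4 silyloxy group sits pseudo-axial to avoid A(1,2) strain with the CH2OBz arm while the C6 silyloxy group and the new C1 alkoxide are pseudo-equatorial, which gives the 4,6-trans and 1,6-trans relationships, and the absolute sense at C6 and C1 is set by the carboxylic acid of the amino acid, which delivers the aldehyde to one enamine face. The step needs 1,4- over 1,2-selectivity, secured by the reversibility of the aldol and the slow addition of 3, and it must stop at the β-hydroxy ketone without dehydration to a phenol or migration of the β,γ-alkene, secured by the low temperature, the weak acid and direct use of crude 6 in step 4.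

**Step 4**
Reactants: 6 (2S,5R,6S)-3-(benzoyloxymethyl)-2,6-bis(tert-butyldimethylsilyloxy)-5-hydroxycyclohex-3-en-1-one
Product: 7 (1R,4S,5R,6R)-3-(benzoyloxymethyl)-4,6-bis(tert-butyldimethylsilyloxy)-5-hydroxycyclohex-2-en-1-yl acetate
Conditions: MeCHO (8 equiv), SmI2 (30 mol%), THF, −10 °C
Reagents that add atoms: acetaldehyde, CC=O
Why: in this Evans–Tishchenko reduction the C1 oxygen and acetaldehyde should deliver hydride within a samarium chelate to the C5 ketone, which gives the C5 alcohol anti to C1–O (cis to the C6 and trans to the C4 silyloxy group) and leaves the acetate on C1.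

**Step 5**
Reactants: 7 (1R,4S,5R,6R)-3-(benzoyloxymethyl)-4,6-bis(tert-butyldimethylsilyloxy)-5-hydroxycyclohex-2-en-1-yl acetate
Product: 8 (1R,4S,5R,6S)-5-(benzoyloxy)-3-(benzoyloxymethyl)-4,6-bis(tert-butyldimethylsilyloxy)cyclohex-2-en-1-yl acetate
Conditions: BzCl (3 equiv), DMAP (0.5 equiv), pyridine, 40 °C
Reagents that add atoms: benzoyl chloride, O=C(Cl)c1ccccc1
Why: DMAP-catalysed acylation of the only free hydroxyl should proceed without acetyl migration because C1–OAc and C5–OH are trans-1,3, and no stereocentre is touched.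

**Step 6**
Reactants: 8 (1R,4S,5R,6S)-5-(benzoyloxy)-3-(benzoyloxymethyl)-4,6-bis(tert-butyldimethylsilyloxy)cyclohex-2-en-1-yl acetate
Product: 9 (1R,4S,5R,6S)-5-(benzoyloxy)-3-(benzoyloxymethyl)-4,6-dihydroxycyclohex-2-en-1-yl acetate
Conditions: HF·pyridine, pyridine, THF, 0 °C to rt
Reagents that add atoms: none
Why: fluoride-mediated desilylation under buffered, weakly acidic conditions should cleave both silyl ethers while avoiding base-induced migration of the C5 benzoate to the neighbouring hydroxyls.

**Compound list**
1 | but-2-yne-1,4-diol | OCC#CCO | starting material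
2 | 4-hydroxybut-2-yn-1-yl benzoate | OCC#CCOC(=O)c1ccccc1 | intermediate
3 | 4-oxobut-2-yn-1-yl benzoate | O=CC#CCOC(=O)c1ccccc1 | intermediate
4 | 1,3-bis(tert-butyldimethylsilyloxy)propan-2-one | CC(C)(C)[Si](C)(C)OCC(=O)CO[Si](C)(C)C(C)(C)C | starting material
5 | (2Z)-3-(benzoyloxymethyl)-4,6-bis(tert-butyldimethylsilyloxy)-5-oxohex-2-enal, both C4 epimers, interconverting | O=C/C=C(/COC(=O)c1ccccc1)C(O[Si](C)(C)C(C)(C)C)C(=O)CO[Si](C)(C)C(C)(C)C | intermediate
6 | (2S,5R,6S)-3-(benzoyloxymethyl)-2,6-bis(tert-butyldimethylsilyloxy)-5-hydroxycyclohex-3-en-1-one (C1 R, C4 S, C6 S in ring numbering) | O[C@@H]1C=C(COC(=O)c2ccccc2)[C@H](O[Si](C)(C)C(C)(C)C)C(=O)[C@H]1O[Si](C)(C)C(C)(C)C | intermediate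
7 | (1R,4S,5R,6R)-3-(benzoyloxymethyl)-4,6-bis(tert-butyldimethylsilyloxy)-5-hydroxycyclohex-2-en-1-yl acetate | CC(=O)O[C@@H]1C=C(COC(=O)c2ccccc2)[C@H](O[Si](C)(C)C(C)(C)C)[C@@H](O)[C@H]1O[Si](C)(C)C(C)(C)C | intermediate
8 | (1R,4S,5R,6S)-5-(benzoyloxy)-3-(benzoyloxymethyl)-4,6-bis(tert-butyldimethylsilyloxy)cyclohex-2-en-1-yl acetate | CC(=O)O[C@@H]1C=C(COC(=O)c2ccccc2)[C@H](O[Si](C)(C)C(C)(C)C)[C@@H](OC(=O)c2ccccc2)[C@H]1O[Si](C)(C)C(C)(C)C | intermediate
9 | (1R,4S,5R,6S)-5-(benzoyloxy)-3-(benzoyloxymethyl)-4,6-dihydroxycyclohex-2-en-1-yl acetate | CC(=O)O[C@@H]1C=C(COC(=O)c2ccccc2)[C@H](O)[C@@H](OC(=O)c2ccccc2)[C@H]1O | target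

**Total steps:** 6. **Longest linear sequence:** 6 (1 → 2 → 3 → 6 → 7 → 8 → 9).

**Steps most likely to fail**

Step 3 (Proposed new method). The enamine may add to the aldehyde carbon and stall at the propargylic aldol. The amine may be trapped by conjugate addition to the ynal. The ketol may lose water and aromatize, or its alkene may move into conjugation. The facial selectivity of the ring closure is unproven, and retro-aldol equilibration would erode the enantiomeric purity. The fallback uses known reaction types and forms the two bonds in separate steps. It sets out from 3 and 4. Hydroiodination of 3 (NaI, AcOH) should give (Z)-2-iodo-4-oxobut-2-en-1-yl benzoate F1. The threonine-catalysed syn-aldol of 4 with F1 should give the acyclic aldol F2 with C6 and C1 set. Silylation (TESOTf, 2,6-lutidine) gives the triethylsilyl ether F3. Intramolecular palladium-catalysed ketone α-alkenylation (Pd(PPh3)4, PhOK, THF) should close C3–C4 to the cyclohexenone triethylsilyl ether F4, in which C4 can equilibrate to the pseudo-axial, 4,6-trans epimer. Selective removal of the triethylsilyl group (PPTS, MeOH) returns to the route at 6.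

Step 4. The hindered, chelating ketone may react slowly, so that retro-aldol ring opening, alkene migration or dehydration compete, and the hydride may not be delivered cleanly from the C1 face. The fallback sets out from 6. Hydroxyl-directed reduction with Me4NBH(OAc)3 (AcOH/MeCN, −30 °C) should give the anti-1,5-diol F5. Candida antarctica lipase B with vinyl acetate should then acetylate the less hindered allylic C1 hydroxyl, which also upgrades the enantiomeric purity. This returns to the route at 7.

Step 5. Acylation of a hydroxyl flanked by two silyl ethers may be too slow, and forcing conditions may cause silyl or acetyl migration. The fallback sets out from 7. HF·pyridine removes both silyl groups to give the triol F6. Trimethyl orthobenzoate with CSA should convert the cis C5/C6 diol into the cyclic orthoester F7. Aqueous acetic acid should open it to the axial benzoate, which in the half-chair with pseudo-axial C4–OH is the C5 benzoate. This returns to the route at 9.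

**Further compounds**
F1 | step 3 | (Z)-2-iodo-4-oxobut-2-en-1-yl benzoate | O=C/C=C(\I)COC(=O)c1ccccc1
F2 | step 3 | (2Z,4R,5S)-5,7-bis(tert-butyldimethylsilyloxy)-4-hydroxy-2-iodo-6-oxohept-2-en-1-yl benzoate | CC(C)(C)[Si](C)(C)OCC(=O)[C@@H](O[Si](C)(C)C(C)(C)C)[C@H](O)/C=C(\I)COC(=O)c1ccccc1
F3 | step 3 | (2Z,4R,5S)-5,7-bis(tert-butyldimethylsilyloxy)-2-iodo-6-oxo-4-(triethylsilyloxy)hept-2-en-1-yl benzoate | CC(C)(C)[Si](C)(C)OCC(=O)[C@@H](O[Si](C)(C)C(C)(C)C)[C@H](O[Si](CC)(CC)CC)/C=C(\I)COC(=O)c1ccccc1
F4 | step 3 | (2S,5R,6S)-3-(benzoyloxymethyl)-2,6-bis(tert-butyldimethylsilyloxy)-5-(triethylsilyloxy)cyclohex-3-en-1-one | CC[Si](CC)(CC)O[C@@H]1C=C(COC(=O)c2ccccc2)[C@H](O[Si](C)(C)C(C)(C)C)C(=O)[C@H]1O[Si](C)(C)C(C)(C)C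
F5 | step 4 | (1R,4S,5R,6S)-3-(benzoyloxymethyl)-4,6-bis(tert-butyldimethylsilyloxy)cyclohex-2-ene-1,5-diol | O[C@@H]1C=C(COC(=O)c2ccccc2)[C@H](O[Si](C)(C)C(C)(C)C)[C@@H](O)[C@H]1O[Si](C)(C)C(C)(C)C
F6 | step 5 | (1R,4S,5R,6R)-3-(benzoyloxymethyl)-4,5,6-trihydroxycyclohex-2-en-1-yl acetate | CC(=O)O[C@@H]1C=C(COC(=O)c2ccccc2)[C@H](O)[C@@H](O)[C@H]1O
F7 | step 5 | cyclic methyl orthobenzoate (2-methoxy-2-phenyl-1,3-dioxolane) across the C5 and C6 oxygens of the triol, mixture at the orthoester carbon | CC(=O)O[C@@H]1C=C(COC(=O)c2ccccc2)[C@H](O)[C@H]2OC(OC)(c3ccccc3)O[C@@H]12
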